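The route rests on cutting the C7–C11 bond of the lactone ring. Because O6, C7 and O8 lie on three neighbouring carbons, C6–C8 is built as an erythro trans-2,3-epoxy alcohol whose C6 oxygen carries a diethylphosphonoacetate. One deprotonation then lets C11 open the C7–C8 epoxide at C7: the C7–C11 bond forms, the five-membered lactone ring closes trans, C7 is set by inversion and O8 is freed for Mitsunobu inversion to the methacrylate, while the phosphonate later delivers the C13 methylene. Precursor 10 is the C5–C10 chain bearing protected CH2O groups at C1 and C5 and a silylated tertiary C10 alcohol; the furanone ring and ten-membered carbocycle follow by alkynyl–aldehyde closure and gold-catalysed cyclisation.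

Key step: step 8

Remark: atoms carry the germacranolide numbers of the target throughout (C1 ketone carbon, C2=C3, C4=C5, C6–O lactone, C7, C8–O ester, C9, C10, C11=C13, C12 lactone carbonyl, C14 methyl, C15 acetoxymethyl carbon); the phosphono lactones are drawn as the C11 epimer trans to the C7 side chain, a centre that is erased in step 10.

Step 1
Reactants: 1 (S)-2-methylglycidol
Product: 2 (R)-2-[(4-methoxybenzyloxy)methyl]-2-methyloxirane
Conditions: NaH, PMBCl, Bu4NI (cat.), THF, 0 °C to rt
Reagents that add atoms: 4-methoxybenzyl chloride, COc1ccc(CCl)cc1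
Why: Williamson etherification of the primary alkoxide leaves the quaternary epoxide carbon untouched, so the configuration of 1 (the future C10) is carried into 2.

Step 2
Reactants: 2 (R)-2-[(4-methoxybenzyloxy)methyl]-2-methyloxirane
Product: 3 (R)-1-(4-methoxybenzyloxy)-2-methylpent-4-en-2-ol
Conditions: CH2=CHMgBr, CuI (10 mol %), THF, −40 to 0 °C; aqueous work-up
Reagents that add atoms: vinylmagnesium bromide, C=C[Mg]Br
Why: Copper-catalysed Grignard opening of the epoxide at its unhindered CH2 terminus keeps the C10–O bond and its configuration and gives the tertiary homoallylic alcohol.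

Step 3
Reactants: 3 (R)-1-(4-methoxybenzyloxy)-2-methylpent-4-en-2-ol
Product: 4 (R)-1-(4-methoxybenzyloxy)-2-methyl-2-(triethylsilyloxy)pent-4-ene
Conditions: TESOTf, 2,6-lutidine, CH2Cl2, −78 to 0 °C
Reagents that add atoms: triethylsilyl trifluoromethanesulfonate, CC[Si](CC)(CC)OS(=O)(=O)C(F)(F)F
Why: Silylation of a tertiary alcohol with a silyl triflate and a hindered base is standard and touches no stereocentre.

Step 4
Reactants: 5 (S)-but-3-ene-1,2-diol
Product: 6 (S)-1-(triethylsilyloxy)but-3-en-2-ol
Conditions: TESCl (1.0 equiv), imidazole, CH2Cl2, −40 to −20 °C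
Reagents that add atoms: chlorotriethylsilane, CC[Si](CC)(CC)Cl
Why: Silyl chlorides discriminate the primary from the secondary allylic hydroxyl at low temperature, so monosilylation leaves the chiral-pool C6 carbinol free and unchanged.

Step 5
Reactants: 4 (R)-1-(4-methoxybenzyloxy)-2-methyl-2-(triethylsilyloxy)pent-4-ene; 6 (S)-1-(triethylsilyloxy)but-3-en-2-ol
Product: 7 (2S,3E,6R)-7-(4-methoxybenzyloxy)-6-methyl-1,6-bis(triethylsilyloxy)hept-3-en-2-ol
Conditions: second-generation Hoveyda–Grubbs catalyst (5 mol %), 6 (2.5 equiv), CH2Cl2, 40 °C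
Reagents that add atoms: none
Why: Olefin cross-metathesis between the readily homodimerising terminal alkene 4 and the slowly homodimerising secondary allylic alcohol 6 gives the cross product, the E geometry of C7=C8 being favoured thermodynamically.

Step 6
Reactants: 7 (2S,3E,6R)-7-(4-methoxybenzyloxy)-6-methyl-1,6-bis(triethylsilyloxy)hept-3-en-2-ol
Product: 8 erythro trans-epoxy alcohol (R)-1-[(2R,3R)-3-[(R)-3-(4-methoxybenzyloxy)-2-methyl-2-(triethylsilyloxy)propyl]oxiran-2-yl]-2-(triethylsilyloxy)ethan-1-ol
Conditions: Ti(OiPr)4, D-(−)-diisopropyl tartrate, t-BuOOH, 4 Å sieves, CH2Cl2, −20 °C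
Reagents that add atoms: tert-butyl hydroperoxide, CC(C)(C)OO
Why: Sharpless asymmetric epoxidation, in which the (S)-carbinol is the fast-reacting, matched partner of the D-(−)-tartrate complex, so oxygen is delivered to the alkene face that gives the erythro trans-epoxide and sets C7 and C8.

Step 7
Reactants: 8 erythro trans-epoxy alcohol; 9 diethylphosphonoacetic acid
Product: 10 epoxy phosphonoacetate (C6 diethylphosphonoacetate of 8)
Conditions: DCC, DMAP (cat.), CH2Cl2, 0 °C to rt
Reagents that add atoms: none
Why: Steglich esterification acylates the secondary alcohol under neutral conditions without opening the epoxide or touching C6.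

Step 8
Reactants: 10 epoxy phosphonoacetate
Product: 13 trans α-phosphono γ-lactone 8-epi-alcohol, via sodium enolate 11 (not isolated), via lactone sodium carbanion 12 (not isolated)
Conditions: NaH (1.1 equiv), THF, 0 °C to rt (not above 40 °C); AcOH quench at 0 °C
Reagents that add atoms: none
Why: NaH removes a proton from the phosphonoacetate CH2 to give 11, whose carbanion C11 attacks epoxide carbon C7 anti to the C7–O bond, forming C7–C11, closing the lactone and releasing the C8 alkoxide, which is protonated at once by the far more acidic C11–H of the product so that the mixture rests as carbanion 12 until the quench. The closest known reaction types are the 5-exo opening of 2,3-epoxy alcohol derivatives by a nucleophile carried on the hydroxyl oxygen and the alkylation of phosphonoacetate or malonate carbanions by epoxides, and the same O6–C12–C11–C7–C6 ring is closed from this tether in intramolecular Horner–Wadsworth–Emmons butenolide syntheses. The five-membered lactone ring closes in the 5-exo-tet mode, the breaking C7–O bond lying outside the new ring. C7 is set by inversion and so by the epoxide configuration fixed in step 6, C6 and C8 are not touched, and C11 settles trans to the C7 side chain by equilibration through 12. The step needs attack at C7 and not at C8 and alkylation at carbon and not at enolate oxygen: the exo mode with the shorter tether allows the collinear approach only at C7, the soft phosphoryl-stabilised carbon gives the stronger bond, and resting as 12 below 40 °C keeps O8 from attacking the lactone carbonyl or phosphorus.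

Step 9
Reactants: 13 trans α-phosphono γ-lactone 8-epi-alcohol
Product: 14 C8 methacrylate of the phosphono lactone (C8 inverted)
Conditions: methacrylic acid, PPh3, DIAD (added last), THF, 0 °C to rt
Reagents that add atoms: methacrylic acid, CC(=C)C(=O)O
Why: Mitsunobu esterification, in which methacrylate displaces the C8 oxyphosphonium in an SN2 step and so inverts C8 to the configuration of the target, while the much less acidic phosphono lactone C–H does not compete as pronucleophile.

Step 10
Reactants: 14 C8 methacrylate of the phosphono lactone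
Product: 15 α-methylene lactone
Conditions: 37 % aq. HCHO, K2CO3, THF, 0 °C to rt
Reagents that add atoms: formaldehyde, C=O
Why: Horner–Wadsworth–Emmons olefination of the α-phosphono lactone with formaldehyde under mild carbonate conditions gives the exocyclic C11=C13 methylene and removes the C11 stereocentre.

Step 11
Reactants: 15 α-methylene lactone
Product: 16 C5 aldehyde
Conditions: (COCl)2, DMSO, CH2Cl2, −78 to −40 °C; then Et3N, −78 to 0 °C
Reagents that add atoms: none
Why: Under Swern conditions chlorodimethylsulfonium chloride cleaves a primary triethylsilyl ether directly to the alkoxysulfonium ion, which base converts into the aldehyde, while the hindered tertiary silyl ether and the PMB ether stay on (selective oxidative deprotection of primary TES ethers).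

Step 12
Reactants: 17 (triphenylphosphoranylidene)acetaldehyde
Product: 19 2-bromo-2-(triphenylphosphoranylidene)acetaldehyde, via bromophosphonium bromide 18 (not isolated)
Conditions: Br2, CH2Cl2, −78 to 0 °C; then Et3N
Reagents that add atoms: bromine, BrBr
Why: Bromination of a carbonyl-stabilised ylide at carbon followed by deprotonation of the phosphonium salt is the standard preparation of α-halo acyl ylides.

Step 13
Reactants: 16 C5 aldehyde; 19 2-bromo-2-(triphenylphosphoranylidene)acetaldehyde
Product: 20 (Z)-2-bromo enal (C5H=C4(Br)–C15HO)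
Conditions: toluene, rt to 40 °C
Reagents that add atoms: none
Why: Wittig olefination with a stabilised ylide places the formyl group trans to the C6 substituent, so bromine ends cis to C6 and the C4=C5 geometry of the target is set.

Step 14
Reactants: 20 (Z)-2-bromo enal; 21 ethynyltrimethylsilane
Product: 22 enynal (C≡C–SiMe3 on C4, cis to C6)
Conditions: PdCl2(PPh3)2 (5 mol %), CuI (10 mol %), Et3N, THF, rt
Reagents that add atoms: none
Why: Sonogashira coupling, in which zerovalent palladium inserts readily into the C–Br bond of the α-bromo enal and the alkynyl group is transferred with retention of the alkene geometry.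

Step 15
Reactants: 22 enynal
Product: 23 enynol (C15 primary allylic alcohol)
Conditions: NaBH4, CeCl3·7H2O, MeOH–THF, −78 °C
Reagents that add atoms: none
Why: Luche reduction delivers hydride 1,2 to the enal at −78 °C and leaves the lactone, the esters and the conjugated methylene lactone untouched.

Step 16
Reactants: 23 enynol
Product: 24 C15 acetate
Conditions: Ac2O, pyridine, DMAP (cat.), CH2Cl2, 0 °C
Reagents that add atoms: acetic anhydride, CC(=O)OC(C)=O
Why: Acylation of the primary allylic alcohol with acetic anhydride and DMAP installs the C15 acetate of the target.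

Step 17
Reactants: 24 C15 acetate
Product: 25 C1 primary alcohol
Conditions: DDQ, CH2Cl2–pH 7 buffer, 0 °C
Reagents that add atoms: none
Why: Oxidative cleavage of the electron-rich PMB ether by DDQ in wet solvent frees the C1 alcohol without touching the silyl ether, the esters or the enyne.

Step 18
Reactants: 25 C1 primary alcohol
Product: 26 1-iodoalkyne
Conditions: N-iodosuccinimide, AgNO3 (10 mol %), acetone, rt, dark
Reagents that add atoms: N-iodosuccinimide, O=C1CCC(=O)N1I
Why: Silver-catalysed iododesilylation with N-iodosuccinimide converts the alkynylsilane directly into the 1-iodoalkyne needed for the chromium coupling.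

Step 19
Reactants: 26 1-iodoalkyne
Product: 27 C1 aldehyde
Conditions: Dess–Martin periodinane, pyridine, CH2Cl2, 0 °C to rt
Reagents that add atoms: none
Why: Dess–Martin oxidation gives the non-enolisable α-silyloxy aldehyde under buffered conditions that the iodoalkyne tolerates.

Step 20
Reactants: 27 C1 aldehyde
Product: 28 ten-membered propargylic alcohol (both C1 epimers)
Conditions: CrCl2 (8 equiv), NiCl2 (2 mol %), THF–DMF, rt, 2 mM (syringe pump)
Reagents that add atoms: none
Why: Intramolecular Nozaki–Hiyama–Kishi reaction, in which the alkynylchromium species formed from the iodoalkyne adds only to the aldehyde and closes the ten-membered ring at C1–C2 under high dilution; both C1 epimers are used since C1 becomes a ketone.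

Step 21
Reactants: 28 ten-membered propargylic alcohol
Product: 29 macrocyclic ynone
Conditions: Dess–Martin periodinane, pyridine, CH2Cl2, 0 °C
Reagents that add atoms: none
Why: Dess–Martin oxidation of the secondary propargylic alcohol gives the ynone and erases the C1 stereocentre.

Step 22
Reactants: 29 macrocyclic ynone
Product: 30 α'-hydroxy ynone
Conditions: HF·pyridine, pyridine, THF, 0 °C
Reagents that add atoms: none
Why: Buffered HF·pyridine removes the triethylsilyl group from the tertiary alcohol while the esters and the lactone are stable to acidic fluoride.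

Step 23
Reactants: 30 α'-hydroxy ynone
Product: 31 goyazensolide 15-acetate (target)
Conditions: Ph3PAuNTf2 (5 mol %), CH2Cl2, rt
Reagents that add atoms: none
Why: Gold-catalysed cycloisomerisation, in which π-activation of the ynone lets the C10 hydroxyl add to C3 in a 5-endo-dig mode across the ring and protodeauration gives the 3(2H)-furanone, a known route from α'-hydroxy ynones.

Compound list

1 | (S)-2-methylglycidol, (S)-(2-methyloxiran-2-yl)methanol | C[C@]1(CO)CO1 | starting material
2 | (R)-2-[(4-methoxybenzyloxy)methyl]-2-methyloxirane | C[C@]1(COCc2ccc(OC)cc2)CO1 | intermediate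
3 | (R)-1-(4-methoxybenzyloxy)-2-methylpent-4-en-2-ol | C=CC[C@@](C)(O)COCc1ccc(OC)cc1 | intermediate
4 | (R)-1-(4-methoxybenzyloxy)-2-methyl-2-(triethylsilyloxy)pent-4-ene (C8–C10, C1, C14 fragment) | C=CC[C@@](C)(O[Si](CC)(CC)CC)COCc1ccc(OC)cc1 | intermediate
5 | (S)-but-3-ene-1,2-diol | C=C[C@H](O)CO | starting material
6 | (S)-1-(triethylsilyloxy)but-3-en-2-ol (C5–C7 fragment) | C=C[C@H](O)CO[Si](CC)(CC)CC | intermediate
7 | (2S,3E,6R)-7-(4-methoxybenzyloxy)-6-methyl-1,6-bis(triethylsilyloxy)hept-3-en-2-ol (C6 allylic alcohol, E C7=C8) | CC[Si](CC)(CC)OC[C@@H](O)/C=C/C[C@@](C)(O[Si](CC)(CC)CC)COCc1ccc(OC)cc1 | intermediate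
8 | erythro trans-epoxy alcohol, (R)-1-[(2R,3R)-3-[(R)-3-(4-methoxybenzyloxy)-2-methyl-2-(triethylsilyloxy)propyl]oxiran-2-yl]-2-(triethylsilyloxy)ethan-1-ol | CC[Si](CC)(CC)OC[C@@H](O)[C@H]1O[C@@H]1C[C@@](C)(O[Si](CC)(CC)CC)COCc1ccc(OC)cc1 | intermediate
9 | diethylphosphonoacetic acid, 2-(diethoxyphosphoryl)acetic acid | CCOP(=O)(CC(=O)O)OCC | starting material
10 | epoxy phosphonoacetate, the C6 2-(diethoxyphosphoryl)acetate of 8 with all configurations of 8 (precursor of the key step) | CC[Si](CC)(CC)OC[C@@H](OC(=O)CP(=O)(OCC)OCC)[C@H]1O[C@@H]1C[C@@](C)(O[Si](CC)(CC)CC)COCc1ccc(OC)cc1 | intermediate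
11 | sodium enolate of 10 (carbanion at C11) | CC[Si](CC)(CC)OC[C@@H](OC(=O)[CH-]P(=O)(OCC)OCC)[C@H]1O[C@@H]1C[C@@](C)(O[Si](CC)(CC)CC)COCc1ccc(OC)cc1.[Na+] | intermediate
12 | sodium salt of 13 (carbanion at C11, free C8 hydroxyl) | CC[Si](CC)(CC)OC[C@H]1OC(=O)[C-](P(=O)(OCC)OCC)[C@@H]1[C@H](O)C[C@@](C)(O[Si](CC)(CC)CC)COCc1ccc(OC)cc1.[Na+] | intermediate
13 | trans α-phosphono γ-lactone alcohol: O6–C12 lactone across C6/C7 with H6 and H7 trans, diethoxyphosphoryl at C11 trans to the C7 chain, C5 as CH2OTES, free C8 hydroxyl epimeric to the target ester, C10 OTES, C1 as CH2OPMB; C6, C7 and C10 as in 31 | CC[Si](CC)(CC)OC[C@H]1OC(=O)[C@@H](P(=O)(OCC)OCC)[C@@H]1[C@H](O)C[C@@](C)(O[Si](CC)(CC)CC)COCc1ccc(OC)cc1 | intermediate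
14 | C8 methacrylate of the phosphono lactone, C8 inverted to the configuration of 31 | CC[Si](CC)(CC)OC[C@H]1OC(=O)[C@@H](P(=O)(OCC)OCC)[C@@H]1[C@@H](OC(=O)C(C)=C)C[C@@](C)(O[Si](CC)(CC)CC)COCc1ccc(OC)cc1 | intermediate
15 | α-methylene lactone (C11=C13) with C8 methacrylate, C5 as CH2OTES, C10 OTES, C1 as CH2OPMB | CC[Si](CC)(CC)OC[C@H]1OC(=O)C(=C)[C@@H]1[C@@H](OC(=O)C(C)=C)C[C@@](C)(O[Si](CC)(CC)CC)COCc1ccc(OC)cc1 | intermediate
16 | C5 aldehyde of 15 (formyl group on C6) | O=C[C@H]1OC(=O)C(=C)[C@@H]1[C@@H](OC(=O)C(C)=C)C[C@@](C)(O[Si](CC)(CC)CC)COCc1ccc(OC)cc1 | intermediate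
17 | (triphenylphosphoranylidene)acetaldehyde | O=CC=P(c1ccccc1)(c1ccccc1)c1ccccc1 | starting material
18 | (1-bromo-2-oxoethyl)triphenylphosphonium bromide | O=CC(Br)[P+](c1ccccc1)(c1ccccc1)c1ccccc1.[Br-] | intermediate
19 | 2-bromo-2-(triphenylphosphoranylidene)acetaldehyde | O=CC(Br)=P(c1ccccc1)(c1ccccc1)c1ccccc1 | intermediate
20 | (Z)-2-bromo enal: C5H=C4(Br)–C15HO on C6, bromine cis and formyl trans to C6 | O=C/C(Br)=C/[C@H]1OC(=O)C(=C)[C@@H]1[C@@H](OC(=O)C(C)=C)C[C@@](C)(O[Si](CC)(CC)CC)COCc1ccc(OC)cc1 | intermediate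
21 | ethynyltrimethylsilane | C[Si](C)(C)C#C | starting material
22 | enynal: C4 carries C≡C–SiMe3 (C3, C2) cis to C6 and the C15 formyl group trans to C6 | O=C/C(C#C[Si](C)(C)C)=C/[C@H]1OC(=O)C(=C)[C@@H]1[C@@H](OC(=O)C(C)=C)C[C@@](C)(O[Si](CC)(CC)CC)COCc1ccc(OC)cc1 | intermediate
23 | enynol: C15 primary allylic alcohol of 22 | OC/C(C#C[Si](C)(C)C)=C/[C@H]1OC(=O)C(=C)[C@@H]1[C@@H](OC(=O)C(C)=C)C[C@@](C)(O[Si](CC)(CC)CC)COCc1ccc(OC)cc1 | intermediate
24 | C15 acetate of 23 | CC(=O)OC/C(C#C[Si](C)(C)C)=C/[C@H]1OC(=O)C(=C)[C@@H]1[C@@H](OC(=O)C(C)=C)C[C@@](C)(O[Si](CC)(CC)CC)COCc1ccc(OC)cc1 | intermediate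
25 | C1 primary alcohol of 24 (PMB removed) | CC(=O)OC/C(C#C[Si](C)(C)C)=C/[C@H]1OC(=O)C(=C)[C@@H]1[C@@H](OC(=O)C(C)=C)C[C@@](C)(O[Si](CC)(CC)CC)CO | intermediate
26 | 1-iodoalkyne of 25 (iodine on C2) | CC(=O)OC/C(C#CI)=C/[C@H]1OC(=O)C(=C)[C@@H]1[C@@H](OC(=O)C(C)=C)C[C@@](C)(O[Si](CC)(CC)CC)CO | intermediate
27 | C1 aldehyde of 26 | CC(=O)OC/C(C#CI)=C/[C@H]1OC(=O)C(=C)[C@@H]1[C@@H](OC(=O)C(C)=C)C[C@@](C)(O[Si](CC)(CC)CC)C=O | intermediate
28 | ten-membered carbocycle C1–C10: C1 secondary propargylic alcohol (both epimers), C2≡C3, C4=C5 with C3 cis to C6, C10 OTES | CC(=O)OC/C1=C/[C@H]2OC(=O)C(=C)[C@@H]2[C@@H](OC(=O)C(C)=C)C[C@@](C)(O[Si](CC)(CC)CC)C(O)C#C1 | intermediate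
29 | macrocyclic ynone (C1 ketone) of 28 | CC(=O)OC/C1=C/[C@H]2OC(=O)C(=C)[C@@H]2[C@@H](OC(=O)C(C)=C)C[C@@](C)(O[Si](CC)(CC)CC)C(=O)C#C1 | intermediate
30 | α'-hydroxy ynone: 29 with free tertiary C10 hydroxyl | CC(=O)OC/C1=C/[C@H]2OC(=O)C(=C)[C@@H]2[C@@H](OC(=O)C(C)=C)C[C@@](C)(O)C(=O)C#C1 | intermediate
31 | goyazensolide 15-acetate, (6R,7R,8S,10R), 4Z, with the 3(2H)-furanone bridging C3 and C10 | C=C(C)C(=O)O[C@H]1C[C@@]2(C)OC(=CC2=O)/C(COC(C)=O)=C\[C@H]2OC(=O)C(=C)[C@H]12 | target

Total step count: 23. Longest linear sequence: 21 steps (1 to 31 through 4, 7, 10, 13, 16, 20 and 28; steps 4 and 12 are side branches).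

Steps most likely to fail

Step 8 (key step). The stabilised carbanion may be too weak a nucleophile to open the epoxide at a temperature low enough to avoid phosphoryl transfer to O8, so that the ester is recovered or attack through enolate oxygen or at C8 takes over. The fallback sets out from 7 and comes back at 13; it replaces the epoxide by the far more electrophilic cyclic sulfate. Allylic alcohol 7 is esterified with 9 (DCC, DMAP) to give allylic phosphonoacetate F1. OsO4 (cat.) with N-methylmorpholine N-oxide then adds two hydroxyls to the E alkene on the face anti to the allylic acyloxy group, the usual sense of osmylation next to an allylic oxygen, to give diol F2 with the C7 and C8 configurations of epoxide 8. SOCl2/Et3N converts it into cyclic sulfite F3, and RuCl3 (cat.)/NaIO4 at 0 °C oxidises this briefly to cyclic sulfate F4. NaH in THF closes the same lactone by attack of C11 at C7, cyclic sulfates being alkylated by malonate-type carbanions at room temperature, and gives sulfate monoester salt F5. Short treatment with a catalytic amount of H2SO4 and one equivalent of water in THF at 0 °C hydrolyses the sulfate and returns 13.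

Step 20. Intermolecular coupling or simple reduction of the iodoalkyne may outpace closure of the strained ten-membered enyne ring. The fallback sets out from 20 and comes back at 28; it closes the ring at C3–C4 with palladium instead of at C1–C2 with chromium. Bromo enal 20 is reduced (NaBH4, CeCl3·7H2O, −78 °C) to bromo allylic alcohol F6 and acetylated to bromo allylic acetate F7. DDQ frees C1 alcohol F8 and Dess–Martin oxidation gives aldehyde F9. Ethynylmagnesium bromide at −78 °C adds to the aldehyde only and gives terminal propargylic alcohol F10 as a mixture of C1 epimers. An intramolecular Sonogashira coupling of the terminal alkyne with the vinyl bromide (Pd(PPh3)4, CuI, Et3N, high dilution) then closes the ring to 28.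

Step 9. Displacement at the hindered C8 oxyphosphonium by the weakly acidic methacrylic acid may be slow, so that elimination toward C9 or recovery of 13 results. The fallback sets out from 13 and comes back at 14; it separates inversion from acylation. A Mitsunobu reaction with the stronger chloroacetic acid gives inverted chloroacetate F11. Thiourea/NaHCO3 in ethanol removes the chloroacetyl group selectively to give C8-inverted alcohol F12. Methacrylic anhydride, Et3N and DMAP acylate it with retention to 14.

Further compounds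

F1 | step 8 | allylic phosphonoacetate, C6 2-(diethoxyphosphoryl)acetate of 7 | CC[Si](CC)(CC)OC[C@@H](OC(=O)CP(=O)(OCC)OCC)/C=C/C[C@@](C)(O[Si](CC)(CC)CC)COCc1ccc(OC)cc1
F2 | step 8 | C7,C8 diol of F1 with the C7 and C8 configurations of 8 | CC[Si](CC)(CC)OC[C@@H](OC(=O)CP(=O)(OCC)OCC)[C@@H](O)[C@H](O)C[C@@](C)(O[Si](CC)(CC)CC)COCc1ccc(OC)cc1
F3 | step 8 | C7,C8 cyclic sulfite of F2 | CC[Si](CC)(CC)OC[C@@H](OC(=O)CP(=O)(OCC)OCC)[C@H]1OS(=O)O[C@@H]1C[C@@](C)(O[Si](CC)(CC)CC)COCc1ccc(OC)cc1
F4 | step 8 | C7,C8 cyclic sulfate of F2 | CC[Si](CC)(CC)OC[C@@H](OC(=O)CP(=O)(OCC)OCC)[C@H]1OS(=O)(=O)O[C@@H]1C[C@@](C)(O[Si](CC)(CC)CC)COCc1ccc(OC)cc1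
F5 | step 8 | sodium C8 sulfate monoester of 13 | CC[Si](CC)(CC)OC[C@H]1OC(=O)[C@@H](P(=O)(OCC)OCC)[C@@H]1[C@H](OS(=O)(=O)[O-])C[C@@](C)(O[Si](CC)(CC)CC)COCc1ccc(OC)cc1.[Na+]
F6 | step 20 | bromo allylic alcohol, C15 alcohol of 20 | OC/C(Br)=C/[C@H]1OC(=O)C(=C)[C@@H]1[C@@H](OC(=O)C(C)=C)C[C@@](C)(O[Si](CC)(CC)CC)COCc1ccc(OC)cc1
F7 | step 20 | bromo allylic acetate, C15 acetate of F6 | CC(=O)OC/C(Br)=C/[C@H]1OC(=O)C(=C)[C@@H]1[C@@H](OC(=O)C(C)=C)C[C@@](C)(O[Si](CC)(CC)CC)COCc1ccc(OC)cc1
F8 | step 20 | C1 alcohol of F7 (PMB removed) | CC(=O)OC/C(Br)=C/[C@H]1OC(=O)C(=C)[C@@H]1[C@@H](OC(=O)C(C)=C)C[C@@](C)(O[Si](CC)(CC)CC)CO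
F9 | step 20 | C1 aldehyde of F8 | CC(=O)OC/C(Br)=C/[C@H]1OC(=O)C(=C)[C@@H]1[C@@H](OC(=O)C(C)=C)C[C@@](C)(O[Si](CC)(CC)CC)C=O
F10 | step 20 | terminal propargylic alcohol from F9 (both C1 epimers) | CC(=O)OC/C(Br)=C/[C@H]1OC(=O)C(=C)[C@@H]1[C@@H](OC(=O)C(C)=C)C[C@@](C)(O[Si](CC)(CC)CC)C(O)C#C
F11 | step 9 | C8 chloroacetate of the phosphono lactone, C8 inverted | CC[Si](CC)(CC)OC[C@H]1OC(=O)[C@@H](P(=O)(OCC)OCC)[C@@H]1[C@@H](OC(=O)CCl)C[C@@](C)(O[Si](CC)(CC)CC)COCc1ccc(OC)cc1
F12 | step 9 | C8 epimer of 13 (free C8 hydroxyl in the configuration of the target) | CC[Si](CC)(CC)OC[C@H]1OC(=O)[C@@H](P(=O)(OCC)OCC)[C@@H]1[C@@H](O)C[C@@](C)(O[Si](CC)(CC)CC)COCc1ccc(OC)cc1
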